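**Numbering used throughout:** 1 syringol; 2 its benzyl ether; 3 dibromide; 4 bis(boronate); 5 resorcinol; 6 iodoresorcinol; 7 aryl aldehyde; 8 aryl alkyne; 9 carbon monoxide; 10 ynone; 11 enaminone; 12 flavone with free 5-OH; 13 5,7-dibenzyl flavone; 14 flavone epoxide; 15 flavonol; 16 3-O-methyl flavonol; 17 target.

## Analysis of the target

Target 17 is a flavone, a 4H-chromen-4-one in which benzo ring A (C4a, C5 to C8, C8a) is fused to pyranone ring C (O1, C2, C3, C4) and a 2,4,5-trimethoxyphenyl ring B sits on C2. It has no stereocentre and no other stereogenic element, so the problem is one of substitution pattern and chemoselectivity only. Ring A is hexasubstituted, with C4a (bearing C4=O), C5–OH, C6–OMe, C7–OH, C8–OMe and C8a–O1 following one another, and C3 of ring C carries a further methoxy group. The sensitive points are the two electron-rich arenes, which are easily oxidised, and the pyranone, which hard nucleophiles open at C2. The two phenols differ in character, since 7-OH is the more acidic and more easily alkylated one whereas 5-OH is held in a hydrogen bond to the C4 carbonyl. The difficulty is to build the fully substituted ring A without regioisomers and to finish with methyl on O3, O6 and O8 but hydrogen on O5 and O7. The route rests on the local symmetry of ring A about the axis through C4a and C7, which makes C5–OH and C6–OMe the mirror images of C8a–O1 and C8–OMe, so that the C4 carbonyl carbon can be brought in as carbon monoxide 9 between the symmetric 2-iodoresorcinol 6 and the terminal carbon of alkyne 8, and either hydroxyl of 6 may become O1.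

## Retrosynthetic reasoning

**17 from 16.** The two O–benzyl bonds at O5 and O7 are cut last. Hydrogenolysis is neutral and touches neither the six methyl ethers nor the pyranone. Because both phenols carry the same group, one operation releases them together.

**16 from 15.** The O3–methyl bond is cut next. In 15 the 3-hydroxyl is the only free hydroxyl, so the forward methylation needs no selectivity between O3, O5 and O7.

**15 from 13 through 14.** The C3–O bond is cut. The ring-forming step leaves hydrogen on C3, because that carbon is the terminal carbon of alkyne 8, so the oxygen has to be added afterwards. C2=C3 is an enol ether double bond (O1–C2=C3) and should accept oxygen from an electrophilic oxygen-transfer reagent. The resulting epoxide 14 should isomerise under acid to the 3-hydroxyflavone 15, since cleavage of its C2–O bond gives a cation stabilised by O1 and by ring B.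

**13 from 12.** The O5–benzyl bond is cut. Oxidising 12 directly would expose a free phenol on a pentaoxygenated ring to the oxidant, and its hydrogen bond to C4=O would lower the nucleophilicity of C2=C3. Capping O5 costs one step, removes both problems and makes the later methylation unambiguous. A benzyl group is chosen because it leaves together with the one on O7.

**12 from 6, 8 and 9.** This is the key disconnection: C4a–C4, C4–C3 and O1–C2 are cut, and ring C falls apart into 6, 9 and 8. It is made here for three reasons.
- All five oxygens of ring A are then already in place on a simple benzene.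
- The iodine of 6 sits between two equivalent hydroxyls, so no regiochemical question arises.
- Three skeletal bonds and one ring form in one operation.

The forward reaction must insert 9 before the alkyne couples (giving ynone 10) and must close the six-membered, not the five-membered, ring (through enaminone 11).

**6 from 5.** The C–I bond is cut. In 5 a single ring carbon is unsubstituted and it lies between the two hydroxyls, so electrophilic iodination can only go there.

**5 from 3 through 4.** The two phenolic C–O bonds are traced back to the C–B bonds of 4 and these to the C–Br bonds of 3. Borylation followed by oxidation installs oxygen exactly where the halogens were, which direct hydroxylation of an arene could not guarantee.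

**3 from 2, and 2 from 1.** The C–Br bonds come from electrophilic bromination, directed by the two methoxy groups to the two positions that are ortho to one and para to the other. Benzylating 1 first marks the future O7 as different from all other oxygens from the outset. Starting material 1 already supplies three of the five oxygens of ring A with the correct methylation pattern.

**8 from 7.** The alkyne is obtained by one-carbon homologation of aldehyde 7 (Ohira–Bestmann). The added carbon becomes C3 of the flavone and the former aldehyde carbon becomes C2.

## Alternatives that were turned down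

Alternative 1: Ring A itself is taken apart at C7–C8 and C4a–C5.
- Disconnection: 1,5-dimethoxypentane-2,4-dione A1 would supply C8, C8a, C4a, C4 and C3, and dimethyl 2-methoxymalonate A2 would supply C5, C6 and C7.
- Forward key step: an alkoxide-mediated double Claisen condensation acylates a terminal methoxymethylene carbon and the central methylene of A1 with the two ester groups of A2. Enolisation gives the aromatic triol 2-methoxy-1-(2,4,6-trihydroxy-3,5-dimethoxyphenyl)ethan-1-one A3. Aroylation and cyclodehydration of A3 in the Allan–Robinson manner would then lead towards 17.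
- For: it is by far the shortest plan, C3 carries its methoxy group from the start, and O5 and O7 need no protection and no late oxidation. On step count and on the C3 problem it is stronger than the chosen route.
- Against: the central methylene of A1 is much more acidic than its termini, so the terminal carbon must react as a dianion. The methoxy groups hinder both nucleophile and electrophile. O-acylation to pyranones and self-condensation of A1 are the usual outcomes of such diketone–malonate pairings. A3 would then enter a high-temperature aroylation with three free hydroxyls and would need a hydrolytic finish.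
- Comparison: the chosen route is roughly twice as long, but ring A comes from an arene whose pattern is fixed by ordinary aromatic substitution, and no C–C bond depends on a choice between C- and O-acylation.

Alternative 2: Ring C is cut at C3–C4 and C2=C3.
- Disconnection: C3 with its methoxy group would come from (methoxymethylene)triphenylphosphorane A4. C4, ring A and, as an aryl ester, C2 with ring B would come from 4-(benzyloxy)-3,5-dimethoxy-2,6-bis[(2,4,5-trimethoxybenzoyl)oxy]benzoyl chloride A5.
- Forward key step: A4 is acylated by the acid chloride function of A5, and the resulting keto ylide olefinates the neighbouring ester carbonyl in an intramolecular Wittig reaction. The product is 7-(benzyloxy)-3,6,8-trimethoxy-4-oxo-2-(2,4,5-trimethoxyphenyl)-4H-chromen-5-yl 2,4,5-trimethoxybenzoate A6.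
- For: the C3 methoxy group arrives directly, neither a pressurised gas nor an oxidation of the finished flavone is needed, and A5 is symmetric. On the C3 problem this plan is stronger than the chosen one.
- Against: A5 is a hexasubstituted benzoyl chloride flanked by two acyloxy groups. Its preparation needs carboxylation of a resorcinol such as 5, double aroylation and chlorination, and acyl transfer between the ortho esters and the acid function is likely. A4 is a non-stabilised, strongly basic ylide that meets three electrophilic carbonyls, and a second equivalent is used up as base. The methoxy group on the ylide carbon hinders the ester olefination. A6 still carries one wasted aroyl unit, which must be hydrolysed from a hindered ester beside a base-sensitive pyranone.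
- Comparison: the length is similar, but the chosen route couples three simple components and wastes no fragment.

Alternative 3: Ring C is cut at C3–C4 and O1–C8a.
- Disconnection: 2-methoxy-1-(2,4,5-trimethoxyphenyl)ethan-1-one A7 would provide ring B, C2, C3 with its methoxy group and O1. 2,4,6-Trifluoro-3,5-dimethoxybenzoyl chloride A8 would provide C4 and ring A.
- Forward key step: the lithium enolate of A7 is C-acylated by A8 and the diketonate oxygen displaces an ortho fluoride in a nucleophilic aromatic substitution. This gives 5,7-difluoro-3,6,8-trimethoxy-2-(2,4,5-trimethoxyphenyl)-4H-chromen-4-one A9.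
- For: it is convergent, the C3 methoxy group is in place, the symmetric electrophile raises no regiochemical question, and the acylation–fluoride displacement cascade is well established for ortho-fluorobenzoyl diketones. The ring closure itself is probably more dependable than the chosen key step.
- Against: A8 is not a readily available material, and substitution on polyfluorinated benzoates favours the para position, not the 3- and 5-positions that must carry methoxy groups. A9 still has C–F where the target has C–OH. Two further substitutions by an oxygen nucleophile are therefore needed on a ring deactivated by two methoxy groups, in competition with attack at C2 that opens the pyranone, and a deprotection follows.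
- Comparison: this plan postpones the oxygenation of ring A, whereas in the chosen route all five oxygens of ring A are in place before ring C is formed.

Key step: step 7

Remark on the chemistry: epoxide 14 is formed as a racemate with the only possible (cis) ring fusion, and both its stereocentres disappear in the same step. The organopalladium species of the catalytic cycle are described in step 7 but carry no compound numbers.

## Route

Step 1
Reactants: 1 2,6-dimethoxyphenol (syringol)
Product: 2 2-(benzyloxy)-1,3-dimethoxybenzene
Conditions: BnBr (1.2 equiv), K2CO3, DMF, 60 °C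
Reagents that add atoms: benzyl bromide, BrCc1ccccc1
Why: Williamson ether synthesis; the phenoxide, although flanked by two methoxy groups, should alkylate cleanly with the reactive benzylic halide in a dipolar aprotic solvent.

Step 2
Reactants: 2 2-(benzyloxy)-1,3-dimethoxybenzene
Product: 3 3-(benzyloxy)-1,5-dibromo-2,4-dimethoxybenzene
Conditions: NBS (2.1 equiv), MeCN, 0 °C to rt, dark
Reagents that add atoms: N-bromosuccinimide, O=C1CCC(=O)N1Br
Why: Electrophilic aromatic bromination; the two positions that are ortho to one methoxy group and para to the other are strongly activated, while the remaining position is only para to the twisted central benzyloxy group and ends up flanked by two bromines, so the reaction should stop at the dibromide. Ionic conditions in the dark should leave the benzylic CH2 alone.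

Step 3
Reactants: 3 3-(benzyloxy)-1,5-dibromo-2,4-dimethoxybenzene
Product: 4 2,2'-[5-(benzyloxy)-4,6-dimethoxy-1,3-phenylene]bis(4,4,5,5-tetramethyl-1,3,2-dioxaborolane)
Conditions: B2pin2 (2.6 equiv), Pd(dppf)Cl2 (5 mol %), KOAc, 1,4-dioxane, 90 °C
Reagents that add atoms: bis(pinacolato)diboron, CC1(C)OB(OC1(C)C)B1OC(C)(C)C(C)(C)O1
Why: Double Miyaura borylation; each C–Br bond has only one ortho substituent, and the weak base KOAc should suppress Suzuki coupling of the product with unreacted bromide. The benzyl ether is inert to these conditions, which is why palladium catalysis is preferred to halogen–lithium exchange.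

Step 4
Reactants: 4 2,2'-[5-(benzyloxy)-4,6-dimethoxy-1,3-phenylene]bis(4,4,5,5-tetramethyl-1,3,2-dioxaborolane)
Product: 5 5-(benzyloxy)-4,6-dimethoxybenzene-1,3-diol
Conditions: H2O2 (30 % aq), NaOH (aq), THF, 0 °C, under N2; then HCl (1 M)
Reagents that add atoms: hydrogen peroxide, OO
Why: Oxidation of the arylboronates by hydroperoxide with 1,2-migration of the aryl group from boron to oxygen, which places each hydroxyl exactly where boron was. Low temperature, short contact time and exclusion of air should protect the electron-rich diol.

Step 5
Reactants: 5 5-(benzyloxy)-4,6-dimethoxybenzene-1,3-diol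
Product: 6 5-(benzyloxy)-2-iodo-4,6-dimethoxybenzene-1,3-diol
Conditions: NIS (1.0 equiv), CH2Cl2–MeCN, −20 °C, dark
Reagents that add atoms: N-iodosuccinimide, O=C1CCC(=O)N1I
Why: Electrophilic aromatic iodination at the only unsubstituted ring carbon, which is ortho to both hydroxyls; the unactivated phenyl ring of the benzyl group cannot compete. One equivalent of a mild iodonium source at low temperature should limit oxidation of the ring, and 6 should be used promptly.

Step 6
Reactants: 7 2,4,5-trimethoxybenzaldehyde
Product: 8 1-ethynyl-2,4,5-trimethoxybenzene
Conditions: dimethyl (1-diazo-2-oxopropyl)phosphonate (1.3 equiv), K2CO3, MeOH, 0 °C to rt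
Reagents that add atoms: dimethyl (1-diazo-2-oxopropyl)phosphonate, COP(=O)(OC)C(=[N+]=[N-])C(C)=O
Why: Ohira–Bestmann variant of the Seyferth–Gilbert homologation; methoxide removes the acetyl group of the reagent, the diazomethylphosphonate anion adds to the aldehyde, and loss of phosphate and then of N2 with a 1,2-hydrogen shift gives the terminal alkyne. The aldehyde has no enolisable position and the mild base tolerates the methyl ethers.

Step 7
Reactants: 6 5-(benzyloxy)-2-iodo-4,6-dimethoxybenzene-1,3-diol; 8 1-ethynyl-2,4,5-trimethoxybenzene (1.5 equiv); 9 carbon monoxide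
Product: 12 7-(benzyloxy)-5-hydroxy-6,8-dimethoxy-2-(2,4,5-trimethoxyphenyl)-4H-chromen-4-one, via ortho-hydroxyaryl ynone 10 (not isolated), via diethylamino enaminone 11 (not isolated)
Conditions: PdCl2(PPh3)2 (5 mol %), CO (20 atm), Et2NH (solvent), 120 °C, autoclave
Reagents that add atoms: none
Why: Zerovalent palladium, generated in the flask from PdCl2(PPh3)2, should add oxidatively to the C–I bond of 6, and the crowded, electron-rich aryl complex of divalent palladium should take up CO 9 to give an aroyl complex before any direct alkynylation. Amine-assisted transfer of the alkynyl group of 8 and reductive elimination then form C4a–C4 and C4–C3 in ynone 10, a copper-free carbonylative Sonogashira coupling. Et2NH adds to the β-carbon of 10, whose carbonyl is activated by a hydrogen bond from an ortho hydroxyl, to give enaminone 11. One phenol oxygen then attacks that same carbon and the amine is expelled, which forms O1–C2 and closes ring C in a net 6-endo-dig mode (an addition–elimination on the enaminone). The closest known reaction type is the palladium-catalysed carbonylative annulation of ortho-iodophenols with terminal alkynes to flavones in a secondary amine, a known reaction applied here to a 2-iodoresorcinol. The selectivity needed is six-membered (flavone) over five-membered (aurone) closure, and it is secured because in 11 the amine-bearing carbon is the only electrophilic site left for the phenol. Regiochemistry on ring A needs no control, since the iodine lies on the mirror plane of 6 and the two hydroxyls are equivalent, so that one becomes O1 and the other the chelated 5-hydroxyl. No stereocentre is created, and the benzyl and methyl ethers are inert to the conditions.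

Step 8
Reactants: 12 7-(benzyloxy)-5-hydroxy-6,8-dimethoxy-2-(2,4,5-trimethoxyphenyl)-4H-chromen-4-one
Product: 13 5,7-bis(benzyloxy)-6,8-dimethoxy-2-(2,4,5-trimethoxyphenyl)-4H-chromen-4-one
Conditions: BnBr (2 equiv), K2CO3, DMF, 70 °C
Reagents that add atoms: benzyl bromide, BrCc1ccccc1
Why: Williamson ether synthesis on the only hydroxyl present; the chelated 5-hydroxyl is a sluggish nucleophile, but its phenoxide forms in warm DMF and benzyl bromide is reactive enough. Anhydrous carbonate should not open the pyranone.

Step 9
Reactants: 13 5,7-bis(benzyloxy)-6,8-dimethoxy-2-(2,4,5-trimethoxyphenyl)-4H-chromen-4-one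
Product: 15 5,7-bis(benzyloxy)-3-hydroxy-6,8-dimethoxy-2-(2,4,5-trimethoxyphenyl)-4H-chromen-4-one, via racemic flavone 2,3-epoxide 14 (not isolated)
Conditions: DMDO (about 0.08 M in acetone, 4 equiv), CH2Cl2, 0 °C to rt; evaporate; then p-TsOH·H2O (0.1 equiv), CH2Cl2, rt
Reagents that add atoms: dimethyldioxirane, CC1(C)OO1
Why: Dioxirane epoxidation of the enol ether double bond C2=C3 by concerted oxygen transfer, followed by acid-catalysed epoxide isomerisation in which the C2–O bond breaks to a cation stabilised by O1 and ring B and loss of the C3 proton gives the 3-hydroxyflavone. The two stereocentres of racemic 14 vanish in this step, and the neutral, nucleophile-free oxidant spares the pyranone.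

Step 10
Reactants: 15 5,7-bis(benzyloxy)-3-hydroxy-6,8-dimethoxy-2-(2,4,5-trimethoxyphenyl)-4H-chromen-4-one
Product: 16 5,7-bis(benzyloxy)-3,6,8-trimethoxy-2-(2,4,5-trimethoxyphenyl)-4H-chromen-4-one
Conditions: MeI (3 equiv), K2CO3, acetone, reflux
Reagents that add atoms: iodomethane, CI
Why: Williamson O-methylation of the acidic enolic 3-hydroxyl, which is the only free hydroxyl in 15, so no selectivity is required.

Step 11
Reactants: 16 5,7-bis(benzyloxy)-3,6,8-trimethoxy-2-(2,4,5-trimethoxyphenyl)-4H-chromen-4-one
Product: 17 5,7-dihydroxy-3,6,8-trimethoxy-2-(2,4,5-trimethoxyphenyl)-4H-chromen-4-one (5,7-dihydroxy-3,6,8,2',4',5'-hexamethoxyflavone)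
Conditions: H2 (1 atm), 10 % Pd/C, EtOAc–MeOH, rt
Reagents that add atoms: none
Why: Catalytic hydrogenolysis of the two benzylic C–O bonds; the tetrasubstituted, cross-conjugated C2=C3 bond of a 3-methoxyflavone and the aryl methyl ethers should not be reduced at atmospheric pressure and room temperature.

## Compound list

1 | 2,6-dimethoxyphenol (syringol) | COc1cccc(OC)c1O | starting material
2 | 2-(benzyloxy)-1,3-dimethoxybenzene | COc1cccc(OC)c1OCc1ccccc1 | intermediate
3 | 3-(benzyloxy)-1,5-dibromo-2,4-dimethoxybenzene | COc1c(Br)cc(Br)c(OC)c1OCc1ccccc1 | intermediate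
4 | 2,2'-[5-(benzyloxy)-4,6-dimethoxy-1,3-phenylene]bis(4,4,5,5-tetramethyl-1,3,2-dioxaborolane) | COc1c(B2OC(C)(C)C(C)(C)O2)cc(B2OC(C)(C)C(C)(C)O2)c(OC)c1OCc1ccccc1 | intermediate
5 | 5-(benzyloxy)-4,6-dimethoxybenzene-1,3-diol | COc1c(O)cc(O)c(OC)c1OCc1ccccc1 | intermediate
6 | 5-(benzyloxy)-2-iodo-4,6-dimethoxybenzene-1,3-diol | COc1c(O)c(I)c(O)c(OC)c1OCc1ccccc1 | intermediate
7 | 2,4,5-trimethoxybenzaldehyde | COc1cc(OC)c(C=O)cc1OC | starting material
8 | 1-ethynyl-2,4,5-trimethoxybenzene | C#Cc1cc(OC)c(OC)cc1OC | intermediate
9 | carbon monoxide | [C-]#[O+] | starting material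
10 | 1-[4-(benzyloxy)-2,6-dihydroxy-3,5-dimethoxyphenyl]-3-(2,4,5-trimethoxyphenyl)prop-2-yn-1-one | COc1cc(OC)c(C#CC(=O)c2c(O)c(OC)c(OCc3ccccc3)c(OC)c2O)cc1OC | intermediate
11 | (2E)-1-[4-(benzyloxy)-2,6-dihydroxy-3,5-dimethoxyphenyl]-3-(diethylamino)-3-(2,4,5-trimethoxyphenyl)prop-2-en-1-one (E isomer drawn; the push–pull double bond isomerises freely and its geometry is lost on ring closure) | CCN(CC)/C(=C/C(=O)c1c(O)c(OC)c(OCc2ccccc2)c(OC)c1O)c1cc(OC)c(OC)cc1OC | intermediate
12 | 7-(benzyloxy)-5-hydroxy-6,8-dimethoxy-2-(2,4,5-trimethoxyphenyl)-4H-chromen-4-one | COc1cc(OC)c(-c2cc(=O)c3c(O)c(OC)c(OCc4ccccc4)c(OC)c3o2)cc1OC | intermediate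
13 | 5,7-bis(benzyloxy)-6,8-dimethoxy-2-(2,4,5-trimethoxyphenyl)-4H-chromen-4-one | COc1cc(OC)c(-c2cc(=O)c3c(OCc4ccccc4)c(OC)c(OCc4ccccc4)c(OC)c3o2)cc1OC | intermediate
14 | rac-5,7-bis(benzyloxy)-2,3-epoxy-6,8-dimethoxy-2-(2,4,5-trimethoxyphenyl)-2,3-dihydro-4H-chromen-4-one (cis-fused oxirane, racemic, one enantiomer drawn) | O=C1[C@H]2O[C@@]2(c2cc(OC)c(OC)cc2OC)Oc2c(OC)c(OCc3ccccc3)c(OC)c(OCc3ccccc3)c21 | intermediate
15 | 5,7-bis(benzyloxy)-3-hydroxy-6,8-dimethoxy-2-(2,4,5-trimethoxyphenyl)-4H-chromen-4-one | COc1cc(OC)c(-c2oc3c(OC)c(OCc4ccccc4)c(OC)c(OCc4ccccc4)c3c(=O)c2O)cc1OC | intermediate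
16 | 5,7-bis(benzyloxy)-3,6,8-trimethoxy-2-(2,4,5-trimethoxyphenyl)-4H-chromen-4-one | COc1cc(OC)c(-c2oc3c(OC)c(OCc4ccccc4)c(OC)c(OCc4ccccc4)c3c(=O)c2OC)cc1OC | intermediate
17 | 5,7-dihydroxy-3,6,8-trimethoxy-2-(2,4,5-trimethoxyphenyl)-4H-chromen-4-one | COc1cc(OC)c(-c2oc3c(OC)c(O)c(OC)c(O)c3c(=O)c2OC)cc1OC | target

## Step count and least certain steps

Total step count: 11. Longest linear sequence: 10 steps (steps 1–5 and 7–11, from 1 to 17); alkyne 8 is made in one further step (step 6).

**Step 7 (key step).** The most likely failure is diversion of the aroyl–palladium intermediate before the alkynyl group is transferred, either by attack of Et2NH on the acyl complex (aminocarbonylation) or by reduction of the C–I bond. The aroyl complex is crowded by two ortho oxygen substituents, and the arene, partly present as its phenoxide, is very electron-rich. Direct coupling without uptake of carbon monoxide, followed by closure to a benzofuran, is the other escape.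

The fallback sets out from 6 and 8 and comes back to the route at 12, passing through 10, which is isolated on this path. It builds the same three bonds by polar chemistry, without palladium and without carbon monoxide. Both hydroxyls of 6 would be capped as methoxymethyl ethers (MOMCl, iPr2NEt, CH2Cl2) to give 1-(benzyloxy)-4-iodo-2,6-dimethoxy-3,5-bis(methoxymethoxy)benzene F1. Alkyne 8 would be deprotonated (n-BuLi, THF, −78 °C) to lithium (2,4,5-trimethoxyphenyl)acetylide F2, and F2 would be acylated with N-methoxy-N-methylcarbamoyl chloride to N-methoxy-N-methyl-3-(2,4,5-trimethoxyphenyl)prop-2-ynamide F3. Iodine–lithium exchange on F1 (n-BuLi, THF, −78 °C) should give [4-(benzyloxy)-3,5-dimethoxy-2,6-bis(methoxymethoxy)phenyl]lithium F4. Addition of F4 to the Weinreb amide F3 and a cold acidic quench should give 1-[4-(benzyloxy)-3,5-dimethoxy-2,6-bis(methoxymethoxy)phenyl]-3-(2,4,5-trimethoxyphenyl)prop-2-yn-1-one F5. Acidic methanolysis of the two acetals of F5 (HCl, MeOH, 40 °C) would release 10, and Et2NH in EtOH would close 10 through 11 to 12.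

**Step 9.** The most likely failure is slow oxygen transfer to the cross-conjugated C2=C3 bond. Oxidation of the benzylic C–H bonds of the benzyl ethers or of the electron-rich ring B could then overtake epoxidation. Adventitious water could also open 14 to a diol instead of letting it isomerise.

The fallback sets out from 13 and comes back to the route at 15. It makes C3 a nucleophile instead of attacking it with an electrophilic oxidant. Deprotonation of 13 at C3 with LiN(iPr)2 (THF, −78 °C) should give [5,7-bis(benzyloxy)-6,8-dimethoxy-4-oxo-2-(2,4,5-trimethoxyphenyl)-4H-chromen-3-yl]lithium F6. Trapping F6 with B(OMe)3 would give dimethyl [5,7-bis(benzyloxy)-6,8-dimethoxy-4-oxo-2-(2,4,5-trimethoxyphenyl)-4H-chromen-3-yl]boronate F7. Oxidation of F7 with H2O2 in AcOH would give 15.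

**Step 8.** The most likely failure is incomplete alkylation of the hydrogen-bonded 5-hydroxyl, which is flanked by C4=O and the 6-methoxy group, or opening of ring C by base if the reaction is forced.

The fallback sets out from 6 and comes back to the route at 13, so that 12 is bypassed. It places the second benzyl group before the carbonyl exists, when the hydroxyl is still an ordinary, unchelated phenol. Treating 6 with one equivalent of BnBr and K2CO3 in acetone should give 3,5-bis(benzyloxy)-2-iodo-4,6-dimethoxyphenol F8 after separation from unchanged 6, which is recycled, and from over-alkylated material. The price is a statistical monoalkylation of two equivalent hydroxyls. F8, 8 and 9 would then be combined under the conditions of step 7. The coupling should pass through 1-[2,4-bis(benzyloxy)-6-hydroxy-3,5-dimethoxyphenyl]-3-(2,4,5-trimethoxyphenyl)prop-2-yn-1-one F9 and its diethylamine adduct (2E)-1-[2,4-bis(benzyloxy)-6-hydroxy-3,5-dimethoxyphenyl]-3-(diethylamino)-3-(2,4,5-trimethoxyphenyl)prop-2-en-1-one F10, neither of them isolated. The single remaining hydroxyl of F10 can only close ring C in one sense, which gives 13 directly.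

**Step 3.** The most likely failure is stalling after the first borylation or hydrodebromination of the electron-rich bromide, which would leave monofunctionalised material that is hard to separate.

The fallback sets out from 3 and comes back to the route at 5, bypassing 4. It replaces the boron detour by direct palladium-catalysed C–O coupling with hydroxide: Pd2(dba)3, di-tert-butyl(2',4',6'-triisopropylbiphenyl-2-yl)phosphine, KOH, 1,4-dioxane–H2O, 100 °C, then acidification. No new compound arises on this path, which is entered below as F0.

## Further compounds

F1 | step 7 | 1-(benzyloxy)-4-iodo-2,6-dimethoxy-3,5-bis(methoxymethoxy)benzene | COCOc1c(I)c(OCOC)c(OC)c(OCc2ccccc2)c1OC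
F2 | step 7 | lithium (2,4,5-trimethoxyphenyl)acetylide | [Li]C#Cc1cc(OC)c(OC)cc1OC
F3 | step 7 | N-methoxy-N-methyl-3-(2,4,5-trimethoxyphenyl)prop-2-ynamide | CON(C)C(=O)C#Cc1cc(OC)c(OC)cc1OC
F4 | step 7 | [4-(benzyloxy)-3,5-dimethoxy-2,6-bis(methoxymethoxy)phenyl]lithium | [Li]c1c(OCOC)c(OC)c(OCc2ccccc2)c(OC)c1OCOC
F5 | step 7 | 1-[4-(benzyloxy)-3,5-dimethoxy-2,6-bis(methoxymethoxy)phenyl]-3-(2,4,5-trimethoxyphenyl)prop-2-yn-1-one | COCOc1c(C(=O)C#Cc2cc(OC)c(OC)cc2OC)c(OCOC)c(OC)c(OCc2ccccc2)c1OC
F6 | step 9 | [5,7-bis(benzyloxy)-6,8-dimethoxy-4-oxo-2-(2,4,5-trimethoxyphenyl)-4H-chromen-3-yl]lithium | [Li]c1c(-c2cc(OC)c(OC)cc2OC)oc2c(OC)c(OCc3ccccc3)c(OC)c(OCc3ccccc3)c2c1=O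
F7 | step 9 | dimethyl [5,7-bis(benzyloxy)-6,8-dimethoxy-4-oxo-2-(2,4,5-trimethoxyphenyl)-4H-chromen-3-yl]boronate | COB(OC)c1c(-c2cc(OC)c(OC)cc2OC)oc2c(OC)c(OCc3ccccc3)c(OC)c(OCc3ccccc3)c2c1=O
F8 | step 8 | 3,5-bis(benzyloxy)-2-iodo-4,6-dimethoxyphenol | COc1c(O)c(I)c(OCc2ccccc2)c(OC)c1OCc1ccccc1
F9 | step 8 | 1-[2,4-bis(benzyloxy)-6-hydroxy-3,5-dimethoxyphenyl]-3-(2,4,5-trimethoxyphenyl)prop-2-yn-1-one | COc1cc(OC)c(C#CC(=O)c2c(O)c(OC)c(OCc3ccccc3)c(OC)c2OCc2ccccc2)cc1OC
F10 | step 8 | (2E)-1-[2,4-bis(benzyloxy)-6-hydroxy-3,5-dimethoxyphenyl]-3-(diethylamino)-3-(2,4,5-trimethoxyphenyl)prop-2-en-1-one | CCN(CC)/C(=C/C(=O)c1c(O)c(OC)c(OCc2ccccc2)c(OC)c1OCc1ccccc1)c1cc(OC)c(OC)cc1OC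
F0 | step 3 | none | none
A1 | alternative 1 | 1,5-dimethoxypentane-2,4-dione | COCC(=O)CC(=O)COC
A2 | alternative 1 | dimethyl 2-methoxymalonate | COC(C(=O)OC)C(=O)OC
A3 | alternative 1 | 2-methoxy-1-(2,4,6-trihydroxy-3,5-dimethoxyphenyl)ethan-1-one | COCC(=O)c1c(O)c(OC)c(O)c(OC)c1O
A4 | alternative 2 | (methoxymethylene)triphenylphosphorane | COC=P(c1ccccc1)(c1ccccc1)c1ccccc1
A5 | alternative 2 | 4-(benzyloxy)-3,5-dimethoxy-2,6-bis[(2,4,5-trimethoxybenzoyl)oxy]benzoyl chloride | COc1cc(OC)c(C(=O)Oc2c(OC)c(OCc3ccccc3)c(OC)c(OC(=O)c3cc(OC)c(OC)cc3OC)c2C(Cl)=O)cc1OC
A6 | alternative 2 | 7-(benzyloxy)-3,6,8-trimethoxy-4-oxo-2-(2,4,5-trimethoxyphenyl)-4H-chromen-5-yl 2,4,5-trimethoxybenzoate | COc1cc(OC)c(-c2oc3c(OC)c(OCc4ccccc4)c(OC)c(OC(=O)c4cc(OC)c(OC)cc4OC)c3c(=O)c2OC)cc1OC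
A7 | alternative 3 | 2-methoxy-1-(2,4,5-trimethoxyphenyl)ethan-1-one | COCC(=O)c1cc(OC)c(OC)cc1OC
A8 | alternative 3 | 2,4,6-trifluoro-3,5-dimethoxybenzoyl chloride | COc1c(F)c(OC)c(F)c(C(Cl)=O)c1F
A9 | alternative 3 | 5,7-difluoro-3,6,8-trimethoxy-2-(2,4,5-trimethoxyphenyl)-4H-chromen-4-one | COc1cc(OC)c(-c2oc3c(OC)c(F)c(OC)c(F)c3c(=O)c2OC)cc1OC
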